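## The problem

Cardopatine (15) is a C2-symmetric cyclobutane whose neighbouring carbons C1 and C2 each carry an ethynyl group, and each alkyne ends at C5 of a 2,2'-bithiophene. No rings are fused: the skeleton is a chain of sp and sp2 carbons hung twice on one saturated four-membered ring. C1 and C2 are the only stereocentres, both R and trans to each other. Because the two arms are identical, trans is also the more stable arrangement, and wherever a centre carries an enolisable group its neighbour steers it to the trans side. The real task is therefore the absolute configuration and keeping it. That configuration is exposed twice: early, when the centres sit α to aldehydes, and late, when they are propargylic C–H carbons that a strong base could isomerise through an allene. The C1–C2 bond is strained and doubly propargylic, so long heating invites homolysis and scrambling, and the thienyl alkynes rule out hydrogenation, strong acid, oxidants and needless light. The outer thiophenes end in free α positions that react with aryl–palladium species, so any coupling that builds the bithiophene must be stopped from growing further. The enabling feature lies in the inner thiophene of each arm, the ring bonded to the alkyne at C2: C5 is its only free α carbon, its C–H bond is the most acidic of the ring and is acidified further by the 2-alkynyl group, and it is the atom that must bond to C2' of the outer ring.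

## Retrosynthesis

**15 to 14.** Two C–Si bonds are added in the retrosynthetic sense, taking 15 back to its bis(trimethylsilyl) derivative 14. The silyl groups build nothing; they occupy the outer α positions so that the preceding coupling stops at the bithiophene. The forward step is a fluoride protodesilylation that must leave the propargylic centres alone.

**14 to 10 and 13.** The two thiophene–thiophene bonds are cut, C5 of each inner ring from the bromine-bearing carbon of 13.
- Moving the cut one bond inward, to the alkyne–thiophene bond, and bringing both thiophenes in as one piece would be about two steps shorter; this is conceded.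
- A conventional cross-coupling of the same inter-ring bond would need a stoichiometric tin, boron or zinc group on one ring.
- The C–H cut is preferred because the cyclobutane-side partner 10 needs neither halogen nor metal, both bithiophenes come from monothiophenes, and the outer ring enters at the last C–C bond-forming step, where analogues could diverge.
- The precursor 10 has half the carbon count of 14 and keeps the C2 symmetry.
- The forward reaction must arylate C5 twice and nowhere else, tolerate two internal alkynes and the silyl caps, and run below the temperature at which the C1–C2 bond is at risk.

**10 to 8 and 9.** The two C(sp)–C(sp2) bonds are cut, giving the C8 diyne 8 and commercial 2-iodothiophene 9. A Sonogashira coupling at room temperature is the mildest way to make these bonds and asks nothing of the sp3 centres. Diyne 8 holds all the stereochemistry in eight carbons; its volatility is the price.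

**8 to 6 to 5.** Each terminal alkyne carbon is removed, tracing 8 through the tetrabromide 6 to the dialdehyde 5 (Corey–Fuchs). A one-step diazophosphonate homologation in basic methanol would be shorter, but 5 is epimerisable and such conditions could erode the configuration. The two-stage route makes its olefin under non-basic conditions and passes through 6, a stable, non-volatile compound at which the enantiopurity can be checked. The lithium stage passes through the diacetylide 7.

**5 to 4 to 3.** No C–C bond is cut; only the oxidation level changes. The diol 4 is the reduction product of the diacid 3, and a Swern oxidation returns the aldehyde level without over-oxidation. The forward oxidation must be cold and the dialdehyde used at once.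

**3 to 2 to 1.** No bond is cut. The (1R,2R) diacid 3 is separated from the commercial racemic trans diacid 1 through a diastereomeric ammonium salt 2. Buying the ring with its trans geometry and resolving it is shorter than any ring construction, at the cost of half the material.

**13 to 11.** The C–Si bond of the capped bromide 13 is cut, leading to 2,5-dibromothiophene 11 through the monolithio compound 12. One bromine–lithium exchange and a silyl quench are all that is asked.

## Roads not taken

**Alternative 1:** The cut removes two ring bonds, C1–C4 and C2–C3, and assembles the cyclobutane from methyl (E)-4-oxo-4-(2-oxo-1,3-oxazolidin-3-yl)but-2-enoate A1 and 1,1-bis(methylsulfanyl)ethene A2.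
- Forward step: a chiral titanium TADDOLate, made from TiCl2(OiPr)2 and a TADDOL diol, chelates the acyl oxazolidinone. The ketene dithioacetal adds to the β carbon and the titanium enolate closes on the thionium carbon, giving the trans cycloadduct A3.
- Merits: both centres are set catalytically in one step, the trans geometry comes from the E alkene, and no material of the wrong series is made.
- Weak points: A3 carries a dithioketal and two different acyl groups that a C2-symmetric target does not need. Desulfurisation with sponge Ni and a reduction are required to reach diol 4, and A1 must be prepared first, so about five operations stand against steps 1 to 3. The bithiophene arms are not addressed, so steps 4 to 10 would follow unchanged.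
- Comparison: in throughput of chiral material this road is better, since a resolution returns at most half of the racemate. The chosen plan sets against it a purchasable ring, purification by crystallisation and fewer steps. The two are compatible, because A3 could feed the same endgame at 4.

**Alternative 2:** The cut is the C3–C4 bond between the two ring methylenes.
- Forward step: t-BuLi exchanges one iodine of trans-4,5-bis(iodomethyl)cyclohexene A4 and the alkyllithium displaces the other iodide in a 4-exo-tet closure, giving trans-bicyclo[4.2.0]oct-3-ene A5. Cleaving the cyclohexene double bond would then release two CH2–CHO arms that already hold both carbons of each ethynyl group.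
- Merits: the absolute configuration can come from a well-controlled asymmetric Diels–Alder reaction of a fumaric ester. After ring closure the ring centres are never α to a carbonyl group, which is safer than passing through dialdehyde 5, and no resolution is needed.
- Weak points: the trans-fused bicycle is strained, so closure competes with elimination, reduction and intermolecular coupling. A5 is a volatile hydrocarbon. Turning CH2–CHO into C≡CH on both arms (enol sulfonate formation and elimination) is less routine than a Corey–Fuchs sequence. About seven steps lead to diyne 8, against six.
- Comparison: this road is better in configurational security. The chosen plan sets against it a shorter sequence of routine reactions from 1 and an enantiopurity check at the stable tetrabromide 6.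

**Alternative 3:** The cut is the C1–C2 bond between the two stereocentres.
- Forward step: the silyl ketene acetal of the (S,Z) lactone 8-methyl-3,4,5,8-tetrahydro-2H-oxocin-2-one A6 undergoes an Ireland–Claisen rearrangement. The eight-membered ring contracts to cis-2-[(E)-prop-1-enyl]cyclobutane-1-carboxylic acid A7, with the carbinol centre transferring its chirality to both ring carbons.
- Merits: one inexpensive stereocentre controls two, and the arms arrive differentiated as carboxyl and propenyl.
- Weak points: the product is cis, so the carboxyl-bearing centre must later be epimerised. The propenyl arm must be cleaved to an aldehyde and the acid adjusted to one before each is homologated separately, which wastes the symmetry of the target. The medium-ring Z lactone itself costs several steps.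
- Comparison: this road is better for analogues with two different arms, which the chosen plan can reach only statistically. For 15 itself it is roughly twice as long.

Key step: step 9

Assumption: the less soluble salt of racemic acid 1 with 1-phenylethylamine is taken to be a 1:1 salt. The amine is used as the enantiomer that crystallises with the (1R,2R) acid; its configuration is not assigned in advance.

## Steps

Step 1
Reactants: 1 (±)-trans-cyclobutane-1,2-dicarboxylic acid
Product: 2 1-phenylethylammonium (1R,2R)-2-carboxycyclobutane-1-carboxylate (1:1 salt)
Conditions: 1-phenylethylamine (1.0 equiv, whichever enantiomer gives the less soluble salt with the 1R,2R acid), EtOH/H2O, reflux, slow cooling to rt; salt recrystallised from EtOH/H2O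
Reagents that add atoms: 1-phenylethylamine, CC(N)c1ccccc1
Why: Classical resolution by diastereomeric salt formation; the two salts differ in solubility, and the less soluble one is recrystallised until its rotation no longer changes. No stereocentre is made; the 1R,2R acid is selected from the racemate.

Step 2
Reactants: 2 1-phenylethylammonium (1R,2R)-2-carboxycyclobutane-1-carboxylate
Product: 3 (1R,2R)-cyclobutane-1,2-dicarboxylic acid
Conditions: 2 M HCl, 0 °C; NaCl saturation, EtOAc extraction
Reagents that add atoms: none
Why: Acid–base liberation of the diacid from its ammonium salt; the amine stays in the aqueous phase as its hydrochloride and can be recovered. The ring centres are not touched.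

Step 3
Reactants: 3 (1R,2R)-cyclobutane-1,2-dicarboxylic acid
Product: 4 [(1R,2R)-cyclobutane-1,2-diyl]dimethanol
Conditions: BH3·SMe2 (3 equiv), THF, 0 °C to rt; MeOH quench, repeated evaporation from MeOH
Reagents that add atoms: none
Why: Borane reduction of carboxylic acids through acyloxyboranes is fast and non-basic, so the α centres cannot enolise. Boron leaves as volatile B(OMe)3, which spares an aqueous extraction of a water-soluble diol.

Step 4
Reactants: 4 [(1R,2R)-cyclobutane-1,2-diyl]dimethanol
Product: 5 (1R,2R)-cyclobutane-1,2-dicarbaldehyde
Conditions: (COCl)2 (2.6 equiv), DMSO (5 equiv), CH2Cl2, −78 °C; Et3N (8 equiv), −78 to −30 °C; cold aqueous NaH2PO4 wash; dried CH2Cl2 solution used directly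
Reagents that add atoms: none
Why: Swern oxidation stops at the aldehyde. Both hydroxyls are activated before base is added and the trans ring geometry disfavours a lactol, so lactone formation should not compete. At low temperature the alkoxysulfonium ylide should collapse faster than the amine can enolise the product.

Step 5
Reactants: 5 (1R,2R)-cyclobutane-1,2-dicarbaldehyde
Product: 6 (1R,2R)-1,2-bis(2,2-dibromoethenyl)cyclobutane
Conditions: CBr4 (4.4 equiv), PPh3 (8.8 equiv), CH2Cl2, 0 °C, 20 min; then 5 in CH2Cl2, 0 °C
Reagents that add atoms: carbon tetrabromide, BrC(Br)(Br)Br
Why: Ramirez dibromoolefination, the first stage of the Corey–Fuchs sequence. Preformed Ph3P=CBr2 reacts with each aldehyde in a Wittig reaction without added base, and the ring centres cease to be α-carbonyl carbons. Compound 6 is stable and non-volatile, so it can be purified on silica and its enantiopurity checked.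

Step 6
Reactants: 6 (1R,2R)-1,2-bis(2,2-dibromoethenyl)cyclobutane
Product: 8 (1R,2R)-1,2-diethynylcyclobutane, via dilithium diacetylide 7 (not isolated)
Conditions: n-BuLi (4.4 equiv), THF, −78 °C, then to 0 °C; H2O; pentane extraction, concentration through a column to a stock solution (not to dryness)
Reagents that add atoms: none
Why: Second stage of the Corey–Fuchs sequence. Bromine–lithium exchange gives a vinylidene carbenoid that undergoes the Fritsch–Buttenberg–Wiechell 1,2-hydrogen shift to the alkyne; a second equivalent of base forms acetylide 7, and water releases 8.

Step 7
Reactants: 8 (1R,2R)-1,2-diethynylcyclobutane; 9 2-iodothiophene (2.4 equiv)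
Product: 10 (1R,2R)-1,2-bis(thiophen-2-ylethynyl)cyclobutane
Conditions: PdCl2(PPh3)2 (4 mol %), CuI (8 mol %), Et3N/THF, degassed, rt
Reagents that add atoms: none
Why: Sonogashira coupling of a terminal alkyne with a reactive heteroaryl iodide proceeds at room temperature. Exclusion of oxygen suppresses oxidative alkyne dimerisation, and the sp3 centres are not involved.

Step 8
Reactants: 11 2,5-dibromothiophene
Product: 13 (5-bromothiophen-2-yl)trimethylsilane, via 5-bromo-2-thienyllithium 12 (not isolated)
Conditions: n-BuLi (1.0 equiv), THF, −78 °C; Me3SiCl (1.1 equiv), −78 °C to rt
Reagents that add atoms: chlorotrimethylsilane, C[Si](C)(C)Cl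
Why: A single bromine–lithium exchange at −78 °C with one equivalent of n-BuLi is selective, because the monolithio species exchanges much more slowly; trapping with Me3SiCl gives the capped bromide.

Step 9
Reactants: 10 (1R,2R)-1,2-bis(thiophen-2-ylethynyl)cyclobutane; 13 (5-bromothiophen-2-yl)trimethylsilane (2.6 equiv)
Product: 14 (1R,2R)-1,2-bis{[5'-(trimethylsilyl)-2,2'-bithiophen-5-yl]ethynyl}cyclobutane
Conditions: Pd(OAc)2 (5 mol %), PCy3·HBF4 (10 mol %), PivOH (30 mol %), K2CO3 (3 equiv), toluene, 90 °C, argon, dark
Reagents that add atoms: none
Why: Pd(OAc)2 and PCy3 should form a zerovalent palladium species that inserts into the carbon–bromine bond of 13. Pivalate replaces bromide on the divalent palladium aryl and removes the C5 proton of one thiophene of 10 in a concerted metalation–deprotonation while the Pd–C5 bond forms, K2CO3 serving as the stoichiometric base. Reductive elimination gives the C5–C2' bond and returns zerovalent palladium, and the cycle repeats on the second arm. The closest known reaction type is the carboxylate-assisted direct arylation of thiophene α positions with aryl and heteroaryl bromides, which is also known to tolerate silyl groups on the thiophene. No ring is closed and no stereocentre is formed; C1 and C2 are spectators, and the insoluble carbonate in toluene and the 90 °C ceiling are chosen so that neither the propargylic C–H bonds nor the strained C1–C2 bond are put at risk. The site selectivity needed is C5–H over the β C–H bonds at C3 and C4, and it is secured because C5 is the only free α position of each ring and the 2-alkynyl group makes its proton the most acidic. Chain growth is excluded because 13 has no α C–H of its own and the SiMe3 group occupies the outer α position of 14. Insertion of the internal alkynes into the aryl–palladium bond is the competing path, and the bulky, electron-rich PCy3 together with the fast pivalate-assisted C–H cleavage is relied on to hold it back.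

Step 10
Reactants: 14 (1R,2R)-1,2-bis{[5'-(trimethylsilyl)-2,2'-bithiophen-5-yl]ethynyl}cyclobutane
Product: 15 cardopatine, (1R,2R)-1,2-bis[(2,2'-bithiophen-5-yl)ethynyl]cyclobutane
Conditions: Bu4NF (2.5 equiv), wet THF, 0 °C to rt, dark
Reagents that add atoms: none
Why: Fluoride-induced protodesilylation; fluoride attacks silicon, the 2-thienyl group leaves as a stabilised carbanion and is protonated by water. The conditions are too weakly basic to remove a propargylic ring proton.

## Compound list

1 | (±)-trans-cyclobutane-1,2-dicarboxylic acid (racemate, trans) | O=C(O)C1CCC1C(=O)O | starting material
2 | 1-phenylethylammonium (1R,2R)-2-carboxycyclobutane-1-carboxylate (amine drawn without its configuration, here and in step 1) | CC([NH3+])c1ccccc1.OC(=O)[C@@H]1CC[C@H]1C([O-])=O | intermediate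
3 | (1R,2R)-cyclobutane-1,2-dicarboxylic acid | O=C(O)[C@@H]1CC[C@H]1C(=O)O | intermediate
4 | [(1R,2R)-cyclobutane-1,2-diyl]dimethanol | OC[C@@H]1CC[C@H]1CO | intermediate
5 | (1R,2R)-cyclobutane-1,2-dicarbaldehyde | O=C[C@@H]1CC[C@H]1C=O | intermediate
6 | (1R,2R)-1,2-bis(2,2-dibromoethenyl)cyclobutane | BrC(Br)=C[C@@H]1CC[C@H]1C=C(Br)Br | intermediate
7 | (1R,2R)-1,2-bis(lithioethynyl)cyclobutane (dilithium diacetylide) | [Li]C#C[C@@H]1CC[C@H]1C#C[Li] | intermediate
8 | (1R,2R)-1,2-diethynylcyclobutane | C#C[C@@H]1CC[C@H]1C#C | intermediate
9 | 2-iodothiophene | Ic1cccs1 | starting material
10 | (1R,2R)-1,2-bis(thiophen-2-ylethynyl)cyclobutane | C(#C[C@@H]1CC[C@H]1C#Cc1cccs1)c1cccs1 | intermediate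
11 | 2,5-dibromothiophene | Brc1ccc(Br)s1 | starting material
12 | 5-bromo-2-thienyllithium | [Li]c1ccc(Br)s1 | intermediate
13 | (5-bromothiophen-2-yl)trimethylsilane | C[Si](C)(C)c1ccc(Br)s1 | intermediate
14 | (1R,2R)-1,2-bis{[5'-(trimethylsilyl)-2,2'-bithiophen-5-yl]ethynyl}cyclobutane | C(#C[C@@H]1CC[C@H]1C#Cc1ccc(-c2ccc([Si](C)(C)C)s2)s1)c1ccc(-c2ccc([Si](C)(C)C)s2)s1 | intermediate
15 | cardopatine, (1R,2R)-1,2-bis[(2,2'-bithiophen-5-yl)ethynyl]cyclobutane | C(#C[C@@H]1CC[C@H]1C#Cc1ccc(-c2cccs2)s1)c1ccc(-c2cccs2)s1 | target

## Step count and risks

Total: 10 steps. Longest linear sequence: 9 steps (steps 1 to 7, 9 and 10). Step 8 is a one-step branch.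

**Step 9 (key step).** Three things may go wrong.
- Insertion of an internal alkyne into the aryl–palladium bond may compete with C–H cleavage.
- The silyl cap may be lost in the basic carboxylate medium, after which the freed α position is arylated again and the chain grows.
- Heating may cause slow stereomutation by homolysis of the C1–C2 bond, or the second arylation may stall.

Fallback, from 10 to 15: the bonds are formed by a Negishi coupling at room temperature without a cap. Compound 10 is deprotonated at both C5 positions with LiN(iPr)2 in THF at −78 °C to give (1R,2R)-1,2-bis[(5-lithiothiophen-2-yl)ethynyl]cyclobutane F1. ZnCl2 converts this into (1R,2R)-1,2-bis{[5-(chlorozincio)thiophen-2-yl]ethynyl}cyclobutane F2. Coupling with 2-bromothiophene under Pd(PPh3)4 at rt to 40 °C then gives 15 directly. No cap is needed because no C–H bond is activated under these conditions, so 13, 14 and step 10 fall away.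

**Step 1.** Discrimination between the two diastereomeric salts may be poor (co-crystallisation or oiling out).

Fallback, from 1 to 4: a covalent separation. Acid 1 is converted with oxalyl chloride into (±)-trans-cyclobutane-1,2-dicarbonyl dichloride F3. This acylates the lithium salt of (S)-4-benzyl-1,3-oxazolidin-2-one to give the diastereomeric bis-imides (1R,2R)-1,2-bis{[(S)-4-benzyl-2-oxo-1,3-oxazolidin-3-yl]carbonyl}cyclobutane F4 and its (1S,2S) diastereomer F5, which are separated by chromatography or crystallisation. Reduction of F4 with LiBH4 in THF/H2O gives diol 4 and returns the auxiliary. The assignment of F4 is to be secured by correlation with the known diol or by crystallography.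

**Step 4.** The α centres may epimerise by amine-induced enolisation (through the cis isomer to the enantiomer), and the small polar dialdehyde may be lost by hydration, oligomerisation or evaporation.

Fallback, from 3 to 5: the aldehyde is reached by reduction and not by oxidation. Acid 3 is coupled with N,O-dimethylhydroxylamine (carbonyldiimidazole activation) to give (1R,2R)-N,N'-dimethoxy-N,N'-dimethylcyclobutane-1,2-dicarboxamide F6. LiAlH4 in THF at −78 to −40 °C, followed by a cold aqueous KHSO4 quench, releases 5 from a chelated tetrahedral intermediate without exposing it to base.

**Step 6.** The C8 diyne may be lost by evaporation during isolation, the rearrangement may stop short, or excess n-BuLi may remove a propargylic proton.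

Fallback, from 6 to 10: the diyne is not isolated. Acetylide 7 is generated as in step 6 and treated with ZnCl2 to give (1R,2R)-1,2-bis[(chlorozincio)ethynyl]cyclobutane F7. This is coupled in the same flask with 9 under Pd(PPh3)4 at rt (Negishi alkynylation), giving 10 and bypassing 8 and the Sonogashira step.

## Further compounds

F1 | step 9 | (1R,2R)-1,2-bis[(5-lithiothiophen-2-yl)ethynyl]cyclobutane | [Li]c1ccc(C#C[C@@H]2CC[C@H]2C#Cc2ccc([Li])s2)s1
F2 | step 9 | (1R,2R)-1,2-bis{[5-(chlorozincio)thiophen-2-yl]ethynyl}cyclobutane | Cl[Zn]c1ccc(C#C[C@@H]2CC[C@H]2C#Cc2ccc([Zn]Cl)s2)s1
F3 | step 1 | (±)-trans-cyclobutane-1,2-dicarbonyl dichloride | O=C(Cl)C1CCC1C(=O)Cl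
F4 | step 1 | (1R,2R)-1,2-bis{[(S)-4-benzyl-2-oxo-1,3-oxazolidin-3-yl]carbonyl}cyclobutane | O=C([C@@H]1CC[C@H]1C(=O)N1[C@@H](Cc2ccccc2)COC1=O)N1[C@@H](Cc2ccccc2)COC1=O
F5 | step 1 | (1S,2S)-1,2-bis{[(S)-4-benzyl-2-oxo-1,3-oxazolidin-3-yl]carbonyl}cyclobutane | O=C([C@H]1CC[C@@H]1C(=O)N1[C@@H](Cc2ccccc2)COC1=O)N1[C@@H](Cc2ccccc2)COC1=O
F6 | step 4 | (1R,2R)-N,N'-dimethoxy-N,N'-dimethylcyclobutane-1,2-dicarboxamide | CON(C)C(=O)[C@@H]1CC[C@H]1C(=O)N(C)OC
F7 | step 6 | (1R,2R)-1,2-bis[(chlorozincio)ethynyl]cyclobutane | Cl[Zn]C#C[C@@H]1CC[C@H]1C#C[Zn]Cl
A1 | alternative 1 | methyl (E)-4-oxo-4-(2-oxo-1,3-oxazolidin-3-yl)but-2-enoate | COC(=O)/C=C/C(=O)N1CCOC1=O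
A2 | alternative 1 | 1,1-bis(methylsulfanyl)ethene | C=C(SC)SC
A3 | alternative 1 | methyl trans-3,3-bis(methylsulfanyl)-2-(2-oxo-1,3-oxazolidine-3-carbonyl)cyclobutane-1-carboxylate, enantiomer shown | COC(=O)[C@@H]1CC(SC)(SC)[C@H]1C(=O)N1CCOC1=O
A4 | alternative 2 | trans-4,5-bis(iodomethyl)cyclohexene, enantiomer shown | C1C=CC[C@H](CI)[C@H]1CI
A5 | alternative 2 | trans-bicyclo[4.2.0]oct-3-ene, enantiomer shown | C1C=CC[C@@H]2CC[C@H]21
A6 | alternative 3 | (S,Z)-8-methyl-3,4,5,8-tetrahydro-2H-oxocin-2-one | O=C1CCC/C=C\[C@H](C)O1
A7 | alternative 3 | cis-2-[(E)-prop-1-enyl]cyclobutane-1-carboxylic acid, enantiomer shown | C/C=C/[C@@H]1CC[C@@H]1C(=O)O
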